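**Plan**

1. Numbering: lactone O1, C2 (C=O), C3, C4, C5; C6 is the CH2 between C3 and ring B (3,4-dihydroxy-5-methoxyphenyl); C7 is the CH2 between C4 and ring A (4-hydroxy-3-methoxyphenyl).
2. Enabling feature: each benzylic carbon sits directly on a ring stereocentre (C6 on C3, C7 on C4), so C6–C3 and C7–C4 can be drawn as the alkenes of a ring-B cinnamate and a ring-A cinnamyl unit already linked through O1–C5; a temporary C6–C7 bond then makes C3–C4–C7–C6 a cyclobutane fused to the lactone.
3. Retrosynthesis: invert C3 (trans to cis lactone), re-form C6–C7, cut C3–C4 and C6–C7 together ([2+2]), then cut the ester bond C2–O1, giving a ring-B cinnamic acid and a ring-A cinnamyl alcohol.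
4. Forward: esterification joins the halves; one photochemical step closes the lactone ring and the cyclobutane; lithium in ammonia cuts C6–C7 again while the lactone is held as its carboxylate and then re-closed; base turns the cis lactone into the trans lactone; the last protecting group is removed.
5. Stereochemistry: C4 (R) is fixed in the cycloaddition by a chiral oxazaborolidine–AlBr3 Lewis acid on the cinnamate carbonyl, relayed through the obligatory cis ring fusion; C3 (R) is set at the end by thermodynamic epimerisation; the stereocentres at C6 and C7 are transient.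
6. Protecting groups: benzyl on ring B (cleaved to aryloxides by lithium/ammonia, which shields this trioxygenated ring from reduction) and isopropyl on ring A (keeps ring A a neutral electron acceptor for the scission; removed last with BCl3).

Key step: step 6

Assumption: the sense of induction of the oxazaborolidine–AlBr3 complex on an acyclic cinnamate cannot be fixed on paper; the enantiomer of the prolinol-derived catalyst is chosen, from a first experiment, so that the (1S,5R) cycloadduct is formed.

**Route**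

Step 1
Reactants: 1 ferulic acid
Product: 2 propan-2-yl (E)-3-[3-methoxy-4-(propan-2-yloxy)phenyl]prop-2-enoate
Conditions: 2-bromopropane (4 equiv), K2CO3 (3 equiv), DMF, 60 °C
Reagents that add atoms: 2-bromopropane, CC(C)Br
Why: Williamson etherification of the phenoxide and SN2 O-alkylation of the carboxylate occur together, giving an isopropyl ether that should withstand the Lewis acid of step 6 and the lithium/ammonia of step 8, and an ester ready for reduction.

Step 2
Reactants: 2 propan-2-yl (E)-3-[3-methoxy-4-(propan-2-yloxy)phenyl]prop-2-enoate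
Product: 3 (E)-3-[3-methoxy-4-(propan-2-yloxy)phenyl]prop-2-en-1-ol
Conditions: DIBAL-H ((Me2CHCH2)2AlH, 2.5 equiv), CH2Cl2, −78 to 0 °C; aqueous potassium sodium tartrate
Reagents that add atoms: none
Why: DIBAL reduction of an α,β-unsaturated ester proceeds by 1,2-hydride delivery only and should give the allylic alcohol with the E alkene intact.

Step 3
Reactants: 4 5-hydroxyvanillin
Product: 5 3,4-bis(benzyloxy)-5-methoxybenzaldehyde
Conditions: benzyl bromide (2.4 equiv), K2CO3 (3 equiv), DMF, 60 °C
Reagents that add atoms: benzyl bromide, BrCc1ccccc1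
Why: Double Williamson etherification of the catechol installs the benzyl ethers that step 8 later converts into reduction-resistant aryloxides.

Step 4
Reactants: 5 3,4-bis(benzyloxy)-5-methoxybenzaldehyde; 6 malonic acid
Product: 8 (E)-3-[3,4-bis(benzyloxy)-5-methoxyphenyl]prop-2-enoic acid, via arylidenemalonic acid 7 (not isolated)
Conditions: pyridine, piperidine (0.1 equiv), 95 °C
Reagents that add atoms: none
Why: Knoevenagel condensation followed by decarboxylation in pyridine (Doebner modification) should give the E cinnamic acid under thermodynamic control.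

Step 5
Reactants: 3 (E)-3-[3-methoxy-4-(propan-2-yloxy)phenyl]prop-2-en-1-ol; 8 (E)-3-[3,4-bis(benzyloxy)-5-methoxyphenyl]prop-2-enoic acid
Product: 9 (E)-3-[3-methoxy-4-(propan-2-yloxy)phenyl]prop-2-en-1-yl (E)-3-[3,4-bis(benzyloxy)-5-methoxyphenyl]prop-2-enoate
Conditions: N,N'-dicyclohexylcarbodiimide (DCC, 1.2 equiv), 4-(dimethylamino)pyridine (0.1 equiv), CH2Cl2, 0 °C to rt
Reagents that add atoms: none
Why: Steglich esterification forms the O1–C2 ester under neutral conditions, avoiding ionisation of the electron-rich cinnamyl alcohol that an acid chloride and HCl would provoke.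

Step 6
Reactants: 9 (E)-3-[3-methoxy-4-(propan-2-yloxy)phenyl]prop-2-en-1-yl (E)-3-[3,4-bis(benzyloxy)-5-methoxyphenyl]prop-2-enoate
Product: 10 (1S,5R,6S,7R)-7-[3,4-bis(benzyloxy)-5-methoxyphenyl]-6-[3-methoxy-4-(propan-2-yloxy)phenyl]-3-oxabicyclo[3.2.0]heptan-2-one (cis-fused; both aryl groups exo)
Conditions: 1-(2-methylphenyl)-3,3-diphenyltetrahydro-1H,3H-pyrrolo[1,2-c][1,3,2]oxazaborole (0.5 equiv, using the enantiomer that gives the (1S,5R) cycloadduct), AlBr3 (0.5 equiv), Ir(ppy)3 (tris(2-phenylpyridinato)iridium, 2 mol%), CH2Cl2 (0.01 M), −78 °C, 450 nm LEDs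
Reagents that add atoms: none
Why: Proposed new method: the AlBr3-activated oxazaborolidine binds the cinnamate carbonyl of 9 and lowers its triplet energy, so that Ir(ppy)3 (trivalent iridium) sensitises only the bound ester, whose α-carbon C3 adds to C4 of the cinnamyl alkene to give a 1,4-diradical with benzylic centres C6 and C7 that couples after intersystem crossing; the closest known reaction types are the chiral-oxazaborolidine-catalysed, iridium-sensitised intermolecular [2+2] photocycloaddition of cinnamate esters with styrenes and the sensitised intramolecular [2+2] cycloaddition of cinnamyl-tethered 1,6-dienes, neither shown with an ester tether under chiral Lewis-acid control. The lactone ring closes by 5-exo-trig radical addition (rule of five) and the cyclobutane by recombination of the two benzylic radicals. C3 is set by the cinnamate face the Lewis acid leaves open, C4 follows because the three-atom O1–C5 tether allows only a cis ring fusion, and C6 and C7 are expected to place both aryl groups exo but are erased in step 8, so any diastereomer at these two centres converges. The step needs enantioface selection, straight rather than crossed regiochemistry and ring closure ahead of dimerisation; the single strongly Lewis-basic carbonyl next to C3 directs the catalyst, the short tether with two benzylic radical termini fixes the regiochemistry, and high dilution suppresses dimerisation. The s-cis ester rotamer needed for closure is the minor one, but a bulky Lewis acid on the carbonyl oxygen should raise its share (as bulky aluminium aryloxides do in radical lactonisations of allyl esters), the unbound ester should not be sensitised, and a triplet that fails to close only returns ester by E/Z isomerisation, from either alkene geometry of which the same diradical is reached.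

Step 7
Reactants: 10 (1S,5R,6S,7R)-7-[3,4-bis(benzyloxy)-5-methoxyphenyl]-6-[3-methoxy-4-(propan-2-yloxy)phenyl]-3-oxabicyclo[3.2.0]heptan-2-one
Product: 11 lithium (1S,2R,3S,4R)-2-[3,4-bis(benzyloxy)-5-methoxyphenyl]-4-(hydroxymethyl)-3-[3-methoxy-4-(propan-2-yloxy)phenyl]cyclobutane-1-carboxylate
Conditions: LiOH·H2O (1.05 equiv), THF/H2O 3:1, rt; evaporate, dry by azeotrope with toluene
Reagents that add atoms: lithium hydroxide, [Li+].[OH-]
Why: Saponification of the strained γ-lactone gives a carboxylate that is inert to dissolving metal, whereas the lactone carbonyl would itself be reduced and its ketyl would open the wrong bond (C3–C6).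

Step 8
Reactants: 11 lithium (1S,2R,3S,4R)-2-[3,4-bis(benzyloxy)-5-methoxyphenyl]-4-(hydroxymethyl)-3-[3-methoxy-4-(propan-2-yloxy)phenyl]cyclobutane-1-carboxylate
Product: 13 (3S,4R)-3-[(3,4-dihydroxy-5-methoxyphenyl)methyl]-4-{[3-methoxy-4-(propan-2-yloxy)phenyl]methyl}oxolan-2-one (the cis lactone), via hydroxy acid 12 (not isolated)
Conditions: Li (about 8 equiv, to a blue colour lasting 10 min), NH3(l)/THF, −78 °C; solid NH4Cl; evaporate; 1 M HCl/EtOAc, rt
Reagents that add atoms: none
Why: In this dissolving-metal (Birch-type) reduction the benzyl ethers of ring B are cleaved to aryloxides that resist further reduction, ring A stays a neutral alkyl aryl ether whose radical anion breaks the strained, doubly benzylic C6–C7 bond (mesolytic cleavage, as in alkali-metal ring opening of 1,2-diarylcyclopropanes and 1,2-diarylcyclobutanes), the benzylic anions are protonated by NH3, and acidification lets the γ-hydroxy acid lactonise with C3 and C4 untouched.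

Step 9
Reactants: 13 (3S,4R)-3-[(3,4-dihydroxy-5-methoxyphenyl)methyl]-4-{[3-methoxy-4-(propan-2-yloxy)phenyl]methyl}oxolan-2-one
Product: 14 (3R,4R)-3-[(3,4-dihydroxy-5-methoxyphenyl)methyl]-4-{[3-methoxy-4-(propan-2-yloxy)phenyl]methyl}oxolan-2-one (the trans lactone)
Conditions: NaOMe (6 equiv), degassed MeOH, argon, 50 °C; 1 M HCl
Reagents that add atoms: none
Why: Base-mediated epimerisation through the lactone enolate runs under thermodynamic control, and since the trans-3,4-dibenzyl lactone is the more stable diastereomer C3 should end as R, while C4, which bears no acidic hydrogen, keeps its configuration.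

Step 10
Reactants: 14 (3R,4R)-3-[(3,4-dihydroxy-5-methoxyphenyl)methyl]-4-{[3-methoxy-4-(propan-2-yloxy)phenyl]methyl}oxolan-2-one
Product: 15 (−)-thujaplicatin, (3R,4R)-3-[(3,4-dihydroxy-5-methoxyphenyl)methyl]-4-[(4-hydroxy-3-methoxyphenyl)methyl]oxolan-2-one
Conditions: BCl3 (5 equiv), CH2Cl2, −78 to 0 °C; H2O
Reagents that add atoms: none
Why: Lewis-acid ether cleavage with BCl3 removes isopropyl aryl ethers (departure of the secondary alkyl group as chloride) far faster than methyl aryl ethers at or below 0 °C, so ring A should be unmasked without loss of either methoxy group or of the lactone configuration.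

**Compound list**

1 | ferulic acid, (E)-3-(4-hydroxy-3-methoxyphenyl)prop-2-enoic acid | COc1cc(/C=C/C(=O)O)ccc1O | starting material
2 | propan-2-yl (E)-3-[3-methoxy-4-(propan-2-yloxy)phenyl]prop-2-enoate | COc1cc(/C=C/C(=O)OC(C)C)ccc1OC(C)C | intermediate
3 | (E)-3-[3-methoxy-4-(propan-2-yloxy)phenyl]prop-2-en-1-ol | COc1cc(/C=C/CO)ccc1OC(C)C | intermediate
4 | 5-hydroxyvanillin, 3,4-dihydroxy-5-methoxybenzaldehyde | COc1cc(C=O)cc(O)c1O | starting material
5 | 3,4-bis(benzyloxy)-5-methoxybenzaldehyde | COc1cc(C=O)cc(OCc2ccccc2)c1OCc1ccccc1 | intermediate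
6 | malonic acid | OC(=O)CC(=O)O | starting material
7 | 2-{[3,4-bis(benzyloxy)-5-methoxyphenyl]methylidene}propanedioic acid (not isolated) | COc1cc(C=C(C(=O)O)C(=O)O)cc(OCc2ccccc2)c1OCc1ccccc1 | intermediate
8 | (E)-3-[3,4-bis(benzyloxy)-5-methoxyphenyl]prop-2-enoic acid | COc1cc(/C=C/C(=O)O)cc(OCc2ccccc2)c1OCc1ccccc1 | intermediate
9 | (E)-3-[3-methoxy-4-(propan-2-yloxy)phenyl]prop-2-en-1-yl (E)-3-[3,4-bis(benzyloxy)-5-methoxyphenyl]prop-2-enoate | O=C(/C=C/c1cc(OCc2ccccc2)c(OCc2ccccc2)c(OC)c1)OC/C=C/c1ccc(OC(C)C)c(OC)c1 | intermediate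
10 | (1S,5R,6S,7R)-7-[3,4-bis(benzyloxy)-5-methoxyphenyl]-6-[3-methoxy-4-(propan-2-yloxy)phenyl]-3-oxabicyclo[3.2.0]heptan-2-one | COc1cc([C@@H]3[C@H]2COC(=O)[C@H]2[C@@H]3c2cc(OCc3ccccc3)c(OCc3ccccc3)c(OC)c2)ccc1OC(C)C | intermediate
11 | lithium (1S,2R,3S,4R)-2-[3,4-bis(benzyloxy)-5-methoxyphenyl]-4-(hydroxymethyl)-3-[3-methoxy-4-(propan-2-yloxy)phenyl]cyclobutane-1-carboxylate | [Li+].[O-]C(=O)[C@@H]1[C@H](CO)[C@@H](c2ccc(OC(C)C)c(OC)c2)[C@H]1c1cc(OCc2ccccc2)c(OCc2ccccc2)c(OC)c1 | intermediate
12 | (2S,3R)-2-[(3,4-dihydroxy-5-methoxyphenyl)methyl]-3-(hydroxymethyl)-4-[3-methoxy-4-(propan-2-yloxy)phenyl]butanoic acid (not isolated) | OC(=O)[C@@H](Cc1cc(O)c(O)c(OC)c1)[C@H](CO)Cc1ccc(OC(C)C)c(OC)c1 | intermediate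
13 | (3S,4R)-3-[(3,4-dihydroxy-5-methoxyphenyl)methyl]-4-{[3-methoxy-4-(propan-2-yloxy)phenyl]methyl}oxolan-2-one | COc1cc(C[C@H]2COC(=O)[C@H]2Cc2cc(O)c(O)c(OC)c2)ccc1OC(C)C | intermediate
14 | (3R,4R)-3-[(3,4-dihydroxy-5-methoxyphenyl)methyl]-4-{[3-methoxy-4-(propan-2-yloxy)phenyl]methyl}oxolan-2-one | COc1cc(C[C@H]2COC(=O)[C@@H]2Cc2cc(O)c(O)c(OC)c2)ccc1OC(C)C | intermediate
15 | (−)-thujaplicatin, (3R,4R)-3-[(3,4-dihydroxy-5-methoxyphenyl)methyl]-4-[(4-hydroxy-3-methoxyphenyl)methyl]oxolan-2-one | COc1cc(C[C@H]2COC(=O)[C@@H]2Cc2cc(O)c(O)c(OC)c2)ccc1O | target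

**Step count and risks**

Total steps: 10. Longest linear sequence: 8 steps (steps 1, 2, 5–10 from ferulic acid; equally steps 3, 4, 5–10 from 5-hydroxyvanillin).

Steps most likely to fail:

Step 6. Too little of the s-cis ester rotamer may be populated, so that triplet decay by E/Z isomerisation and intermolecular cycloaddition outrun ring closure. Facial discrimination by the Lewis acid may be weak, and the Lewis acid may ionise the electron-rich cinnamyl C5–O1 bond. The fallback uses known chemistry only, sets out from 2 and 5 and comes back at 14. Hydrogenation of 2 (H2, Pd/C, EtOAc) gives propan-2-yl 3-[3-methoxy-4-(propan-2-yloxy)phenyl]propanoate F1, and LiOH gives 3-[3-methoxy-4-(propan-2-yloxy)phenyl]propanoic acid F2. Me3CCOCl/Et3N converts this into the pivalic mixed anhydride F3, which acylates lithiated (S)-4-benzyl-1,3-oxazolidin-2-one to give (4S)-4-benzyl-3-{3-[3-methoxy-4-(propan-2-yloxy)phenyl]propanoyl}-1,3-oxazolidin-2-one F4. Evans alkylation (NaN(SiMe3)2, tert-butyl bromoacetate, THF, −78 °C) occurs anti to the auxiliary benzyl group and gives tert-butyl (3R)-3-{[(4S)-4-benzyl-2-oxo-1,3-oxazolidin-3-yl]carbonyl}-4-[3-methoxy-4-(propan-2-yloxy)phenyl]butanoate F5. LiBH4 removes the auxiliary to give tert-butyl (3R)-3-(hydroxymethyl)-4-[3-methoxy-4-(propan-2-yloxy)phenyl]butanoate F6, which TsOH in warm toluene closes to (4R)-4-{[3-methoxy-4-(propan-2-yloxy)phenyl]methyl}oxolan-2-one F7. In parallel 5 is reduced (NaBH4, MeOH) to [3,4-bis(benzyloxy)-5-methoxyphenyl]methanol F8 and converted (PBr3, CH2Cl2) into 1,2-bis(benzyloxy)-5-(bromomethyl)-3-methoxybenzene F9. Deprotonation of F7 with LiN(SiMe3)2 (THF, −78 °C) and alkylation with F9 trans to the C4 substituent gives (3R,4R)-3-{[3,4-bis(benzyloxy)-5-methoxyphenyl]methyl}-4-{[3-methoxy-4-(propan-2-yloxy)phenyl]methyl}oxolan-2-one F10, and hydrogenolysis (H2, Pd/C, EtOAc) returns to 14.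

Step 8. Birch over-reduction or O-dealkylation of ring A may compete with C6–C7 scission, or scission may stall, leaving the cyclobutane. The fallback replaces electron transfer by catalytic hydrogenolysis, sets out from 10 (step 7 is then not needed) and comes back at 13. H2 (1 atm), Pd/C in EtOAc/MeOH first removes the benzyl ethers to give (1S,5R,6S,7R)-7-(3,4-dihydroxy-5-methoxyphenyl)-6-[3-methoxy-4-(propan-2-yloxy)phenyl]-3-oxabicyclo[3.2.0]heptan-2-one F11. Forcing conditions (H2 50 bar, Pd(OH)2/C, AcOH, 70 °C) then hydrogenolyse the strained doubly benzylic C6–C7 bond, as is known for arylcyclopropanes and benzocyclobutenes, and give 13 with the lactone intact.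

Step 9. The catecholate may be oxidised by traces of air in the basic medium, or equilibration may stay incomplete. The fallback epimerises a phenol-free substrate, sets out from 13 and comes back at 14. Benzyl bromide/K2CO3 in acetone re-protects the catechol to give (3S,4R)-3-{[3,4-bis(benzyloxy)-5-methoxyphenyl]methyl}-4-{[3-methoxy-4-(propan-2-yloxy)phenyl]methyl}oxolan-2-one F12. NaOMe in MeOH then equilibrates C3 to the trans lactone F10 (the compound of the first fallback), and H2, Pd/C removes the benzyl ethers to give 14.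

Further compounds
F1 | step 6 | propan-2-yl 3-[3-methoxy-4-(propan-2-yloxy)phenyl]propanoate | COc1cc(CCC(=O)OC(C)C)ccc1OC(C)C
F2 | step 6 | 3-[3-methoxy-4-(propan-2-yloxy)phenyl]propanoic acid | COc1cc(CCC(=O)O)ccc1OC(C)C
F3 | step 6 | 2,2-dimethylpropanoic 3-[3-methoxy-4-(propan-2-yloxy)phenyl]propanoic anhydride | COc1cc(CCC(=O)OC(=O)C(C)(C)C)ccc1OC(C)C
F4 | step 6 | (4S)-4-benzyl-3-{3-[3-methoxy-4-(propan-2-yloxy)phenyl]propanoyl}-1,3-oxazolidin-2-one | COc1cc(CCC(=O)N2[C@@H](Cc3ccccc3)COC2=O)ccc1OC(C)C
F5 | step 6 | tert-butyl (3R)-3-{[(4S)-4-benzyl-2-oxo-1,3-oxazolidin-3-yl]carbonyl}-4-[3-methoxy-4-(propan-2-yloxy)phenyl]butanoate | COc1cc(C[C@H](CC(=O)OC(C)(C)C)C(=O)N2[C@@H](Cc3ccccc3)COC2=O)ccc1OC(C)C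
F6 | step 6 | tert-butyl (3R)-3-(hydroxymethyl)-4-[3-methoxy-4-(propan-2-yloxy)phenyl]butanoate | COc1cc(C[C@H](CC(=O)OC(C)(C)C)CO)ccc1OC(C)C
F7 | step 6 | (4R)-4-{[3-methoxy-4-(propan-2-yloxy)phenyl]methyl}oxolan-2-one | COc1cc(C[C@H]2COC(=O)C2)ccc1OC(C)C
F8 | step 6 | [3,4-bis(benzyloxy)-5-methoxyphenyl]methanol | COc1cc(CO)cc(OCc2ccccc2)c1OCc1ccccc1
F9 | step 6 | 1,2-bis(benzyloxy)-5-(bromomethyl)-3-methoxybenzene | COc1cc(CBr)cc(OCc2ccccc2)c1OCc1ccccc1
F10 | step 6 | (3R,4R)-3-{[3,4-bis(benzyloxy)-5-methoxyphenyl]methyl}-4-{[3-methoxy-4-(propan-2-yloxy)phenyl]methyl}oxolan-2-one | COc1cc(C[C@H]2COC(=O)[C@@H]2Cc2cc(OCc3ccccc3)c(OCc3ccccc3)c(OC)c2)ccc1OC(C)C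
F11 | step 8 | (1S,5R,6S,7R)-7-(3,4-dihydroxy-5-methoxyphenyl)-6-[3-methoxy-4-(propan-2-yloxy)phenyl]-3-oxabicyclo[3.2.0]heptan-2-one | COc1cc([C@@H]3[C@H]2COC(=O)[C@H]2[C@@H]3c2cc(O)c(O)c(OC)c2)ccc1OC(C)C
F12 | step 9 | (3S,4R)-3-{[3,4-bis(benzyloxy)-5-methoxyphenyl]methyl}-4-{[3-methoxy-4-(propan-2-yloxy)phenyl]methyl}oxolan-2-one | COc1cc(C[C@H]2COC(=O)[C@H]2Cc2cc(OCc3ccccc3)c(OCc3ccccc3)c(OC)c2)ccc1OC(C)C
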